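Ring A of hansfordiol C is a 5-alkylresorcinol: hydroxyls on C1 and C3, the C17 chain on C5. This 1,3,5-pattern is a dehydrogenated, enolised 5-alkylcyclohexane-1,3-dione, so ring bonds C5–C6 and C1–C2 are disconnected to dimethyl malonate and a C21 (E)-methyl enone that already carries the (S)-carbinol, C15′. In one operation, conjugate addition followed by Claisen ring closure forges both bonds and the carbocycle; bromine-mediated dehydrogenation and loss of the ester carbon then reveal the arene. The precursor, (S,E)-19-hydroxyhenicos-3-en-2-one, is used with its alcohol unprotected and is made from hexadecanolide by catalytic asymmetric ethylation and Wittig olefination.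

Key step: step 6

Remarks on the chemistry (assumptions):
- The side chain is ring–(CH2)14–CH(OH)–CH2CH3 with (S) at C15′. Because C4 of the enone becomes ring C5, the enone must be the C21 compound with exactly fourteen CH2 groups between C4 and C19.
- The alcohol is carried free after step 3. It is a spectator toward methoxide, and a silyl ether would not be expected to survive the HBr released during aromatisation.
- The (1R,2R)-ligand in step 3 is assumed to show its usual Si-face preference. The configuration of 6 would be confirmed (Mosher esters), and the (1S,2S)-ligand used if the sense were opposite.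

Step 1
Reactants: 1 hexadecanolide (oxacycloheptadecan-2-one); 2 methanol
Product: 3 methyl 16-hydroxyhexadecanoate
Conditions: MeOH (solvent), H2SO4 (cat.), reflux; NaHCO3 work-up
Reagents that add atoms: methanol (2), CO
Why: Acid-catalysed transesterification (Fischer-type methanolysis) of an unstrained macrolactone, driven to the open-chain hydroxy ester by the large excess of methanol.

Step 2
Reactants: 3 methyl 16-hydroxyhexadecanoate
Product: 4 methyl 16-oxohexadecanoate
Conditions: TEMPO (10 mol%), PhI(OAc)2 (1.1 equiv), CH2Cl2, rt; filtration through silica
Reagents that add atoms: none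
Why: Oxoammonium (TEMPO)-catalysed oxidation of a primary alcohol stops at the aldehyde in the absence of water and leaves the ester untouched; the acetic acid formed is removed before the organozinc step.

Step 3
Reactants: 4 methyl 16-oxohexadecanoate; 5 diethylzinc
Product: 6 methyl (S)-16-hydroxyoctadecanoate
Conditions: Et2Zn (2 equiv), Ti(OiPr)4 (1.2 equiv), (1R,2R)-N,N′-(cyclohexane-1,2-diyl)bis(trifluoromethanesulfonamide) (5 mol%), toluene, −20 °C; then 1 M HCl
Reagents that add atoms: diethylzinc (5), CC[Zn]CC
Why: Titanium bis(sulfonamide)-catalysed enantioselective addition of a dialkylzinc to an aldehyde: the chiral complex formed from Ti(OiPr)4 and the ligand binds the aldehyde and ethyl is delivered to its Si face, setting the (S)-carbinol (the later C15′) under reagent control, while the methyl ester is inert to the organozinc at −20 °C.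

Step 4
Reactants: 6 methyl (S)-16-hydroxyoctadecanoate
Product: 7 (S)-16-hydroxyoctadecanal
Conditions: iBu2AlH (2.2 equiv), CH2Cl2, −78 °C; MeOH at −78 °C, then aq. KNaC4H4O6
Reagents that add atoms: none
Why: Low-temperature partial reduction of an ester with iBu2AlH: the first equivalent turns the hydroxyl into an aluminium alkoxide, the second gives a tetrahedral aluminium hemiacetal that persists at −78 °C and releases the aldehyde only on quench, and the carbinol centre is not involved.

Step 5
Reactants: 7 (S)-16-hydroxyoctadecanal; 8 1-(triphenylphosphoranylidene)propan-2-one
Product: 9 (S,E)-19-hydroxyhenicos-3-en-2-one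
Conditions: Ph3P=CHC(O)CH3 (1.2 equiv), toluene, 80 °C
Reagents that add atoms: 1-(triphenylphosphoranylidene)propan-2-one (8), CC(=O)C=P(c1ccccc1)(c1ccccc1)c1ccccc1
Why: Wittig olefination with a ketone-stabilised ylide, which reacts only with the aldehyde, tolerates the free hydroxyl and should give the (E)-enone, as stabilised ylides do.

Step 6
Reactants: 9 (S,E)-19-hydroxyhenicos-3-en-2-one; 10 dimethyl malonate
Product: 12 methyl 6-[(S)-15-hydroxyheptadecyl]-2,4-dioxocyclohexane-1-carboxylate, via malonate Michael adduct 11 (not isolated)
Conditions: NaOMe (1.3 equiv), dimethyl malonate (1.3 equiv), MeOH–THF, reflux; then cold 1 M HCl to pH 3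
Reagents that add atoms: dimethyl malonate (10), COC(=O)CC(=O)OC
Why: Methoxide generates the malonate anion, which adds reversibly in conjugate fashion to C4 of enone 9 (ring A bond C5–C6) to give adduct 11; proton transfer then forms the methyl-ketone enolate at C1 of the enone, which attacks one malonate ester carbonyl and expels methoxide (ring A bond C1–C2). The closest known reaction type is the Michael–Claisen (Dieckmann-type) annulation of alk-3-en-2-ones with malonic esters, the classical entry to 5-alkylcyclohexane-1,3-diones and olivetol-type resorcinols. The new six-membered ring, the future ring A, closes in a 6-exo-trig mode; the other ketone enolate (C3 side) could reach an ester only through a four-membered transition state, so the constitution is fixed. Two ring stereocentres arise (the carbons bearing the ester and the side chain); they are not controlled, the ester-bearing one equilibrates under the basic conditions (trans expected), and both disappear on aromatisation, while C15′ lies far from any acidic position and is untouched. The selectivity needed is 1,4- over 1,2-addition and a single Claisen mode without self-condensation of the enone: the soft, reversibly adding malonate in slight excess secures the first, ring-size constraints the second, and the sequence is pulled forward by deprotonation of the product to its stabilised β-diketone enolate, from which 12 is released on acidification. The free secondary hydroxyl does not interfere because it is less acidic than malonate and methanol is the solvent.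

Step 7
Reactants: 12 methyl 6-[(S)-15-hydroxyheptadecyl]-2,4-dioxocyclohexane-1-carboxylate
Product: 14 methyl 2,4-dihydroxy-6-[(S)-15-hydroxyheptadecyl]benzoate, via 3-bromo diketo ester 13 (not isolated)
Conditions: Br2 (1.0 equiv), DMF, 0 °C to rt, then 80 °C; aq. NaHCO3 work-up
Reagents that add atoms: none
Why: Halogenative aromatisation of a dihydroresorcylate: the enolised β-diketone is brominated (kinetically at C3, giving 13), bromine transposes under the HBr formed, HBr is lost on heating and the cyclohexadienone tautomerises to the phenol; the remote alcohol can at worst be formylated by DMF/HBr, which step 8 reverses, and any ester already lost at this stage converges in step 8.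

Step 8
Reactants: 14 methyl 2,4-dihydroxy-6-[(S)-15-hydroxyheptadecyl]benzoate
Product: 16 hansfordiol C (5-[(S)-15-hydroxyheptadecyl]benzene-1,3-diol), via resorcylic acid 15 (not isolated)
Conditions: NaOH (2.5 M aq.), MeOH, reflux, Ar; then 2 M HCl to pH 1, 60 °C
Reagents that add atoms: none
Why: Saponification of the salicylate-type ester gives β-resorcylic acid 15, which undergoes protodecarboxylation readily (ipso-protonation of the electron-rich ring, then loss of CO2) in the hot medium and on acidification; the secondary carbinol is inert to hydroxide and to brief dilute acid.

Compound list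
1 | hexadecanolide (oxacycloheptadecan-2-one) | O=C1CCCCCCCCCCCCCCCO1 | starting material
2 | methanol | CO | starting material
3 | methyl 16-hydroxyhexadecanoate | OCCCCCCCCCCCCCCCC(=O)OC | intermediate
4 | methyl 16-oxohexadecanoate | O=CCCCCCCCCCCCCCCC(=O)OC | intermediate
5 | diethylzinc | CC[Zn]CC | starting material
6 | methyl (S)-16-hydroxyoctadecanoate | CC[C@H](O)CCCCCCCCCCCCCCC(=O)OC | intermediate
7 | (S)-16-hydroxyoctadecanal | CC[C@H](O)CCCCCCCCCCCCCCC=O | intermediate
8 | 1-(triphenylphosphoranylidene)propan-2-one | CC(=O)C=P(c1ccccc1)(c1ccccc1)c1ccccc1 | starting material
9 | (S,E)-19-hydroxyhenicos-3-en-2-one | CC[C@H](O)CCCCCCCCCCCCCC/C=C/C(C)=O | intermediate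
10 | dimethyl malonate | COC(=O)CC(=O)OC | starting material
11 | dimethyl 2-[(19S)-19-hydroxy-2-oxohenicosan-4-yl]malonate (Michael adduct, formed in the flask, C4 uncontrolled) | CC[C@H](O)CCCCCCCCCCCCCCC(CC(C)=O)C(C(=O)OC)C(=O)OC | intermediate
12 | methyl 6-[(S)-15-hydroxyheptadecyl]-2,4-dioxocyclohexane-1-carboxylate (ring centres uncontrolled, keto–enol mixture) | CC[C@H](O)CCCCCCCCCCCCCCC1CC(=O)CC(=O)C1C(=O)OC | intermediate
13 | methyl 3-bromo-6-[(S)-15-hydroxyheptadecyl]-2,4-dioxocyclohexane-1-carboxylate (formed in the flask) | CC[C@H](O)CCCCCCCCCCCCCCC1CC(=O)C(Br)C(=O)C1C(=O)OC | intermediate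
14 | methyl 2,4-dihydroxy-6-[(S)-15-hydroxyheptadecyl]benzoate | CC[C@H](O)CCCCCCCCCCCCCCc1cc(O)cc(O)c1C(=O)OC | intermediate
15 | 2,4-dihydroxy-6-[(S)-15-hydroxyheptadecyl]benzoic acid (formed in the flask) | CC[C@H](O)CCCCCCCCCCCCCCc1cc(O)cc(O)c1C(=O)O | intermediate
16 | hansfordiol C, 5-[(S)-15-hydroxyheptadecyl]benzene-1,3-diol | CC[C@H](O)CCCCCCCCCCCCCCc1cc(O)cc(O)c1 | target

Total step count: 8
Longest linear sequence: 8 steps (1 to 16)

Steps most likely to fail

1. Step 7 (aromatisation). What may go wrong: bromination beyond one equivalent on the enol or on the electron-rich resorcinol ring once it forms, incomplete loss of HBr, and acid-promoted esterification of the carbinol during heating. The fallback avoids halogen altogether and sets out from 12. Saponification and decarboxylation come first (aq. NaOH/MeOH, reflux, then HCl) and give 5-[(S)-15-hydroxyheptadecyl]cyclohexane-1,3-dione F1. F1 is then dehydrogenated over Pd/C in refluxing mesitylene under an argon sweep, a known catalytic dehydrogenation of cyclohexane-1,3-diones to resorcinols. The fallback comes back to the route at 16.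

2. Step 4 (partial reduction). What may go wrong: over-reduction to the primary alcohol if the aluminium hemiacetal collapses before the quench, or uneven reduction if the waxy ester precipitates at −78 °C. The fallback sets out from 6 and separates reduction from oxidation-level adjustment. LiAlH4 in THF reduces the ester fully to (S)-octadecane-1,16-diol F2. TEMPO/PhI(OAc)2 in CH2Cl2 then oxidises only the primary hydroxyl, since oxoammonium oxidation strongly prefers primary over secondary alcohols. The fallback comes back at 7.

3. Step 3 (asymmetric ethylation). What may go wrong: incomplete facial selectivity, or loss of aldehyde through enolisation and aldol pathways, leaving 6 below the enantiopurity required. The fallback sets out from 4 and replaces catalytic induction by a resolution. CH2=CHMgBr (THF, −78 °C) adds to the aldehyde and gives racemic methyl 16-hydroxyoctadec-17-enoate F3. Sharpless kinetic resolution (Ti(OiPr)4, L-(+)-diisopropyl tartrate, t-BuOOH, 4 Å sieves, CH2Cl2, −20 °C, run past half conversion) consumes the (S)-carbinol as its epoxy alcohol and leaves methyl (R)-16-hydroxyoctadec-17-enoate F4. Hydrogenation of the vinyl group (H2, Pt/C, EtOAc) converts F4 into 6; the descriptor changes from R to S only because ethyl ranks below the long chain. The fallback comes back at 6.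

Further compounds
F1 | step 7 | 5-[(S)-15-hydroxyheptadecyl]cyclohexane-1,3-dione | CC[C@H](O)CCCCCCCCCCCCCCC1CC(=O)CC(=O)C1
F2 | step 4 | (S)-octadecane-1,16-diol | CC[C@H](O)CCCCCCCCCCCCCCCO
F3 | step 3 | methyl 16-hydroxyoctadec-17-enoate (racemic) | C=CC(O)CCCCCCCCCCCCCCC(=O)OC
F4 | step 3 | methyl (R)-16-hydroxyoctadec-17-enoate | C=C[C@H](O)CCCCCCCCCCCCCCC(=O)OC
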